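**Plan**

- Numbering used throughout: oxolane O1, C2 (4-hydroxyphenyl), C3 (bears C3a, the CH2OAc carbon), C4 (bears C4a, the CH(OAc)-anisyl carbon), C5 (H2).
- Feature: C2 carries both an aryl group and the ring oxygen. In an open-chain precursor it is the CH2 of a 4-oxybenzyl ether on the C5 oxygen, and its activated C–H bond can take up a carbene generated at C3.
- Retrosynthesis: the acetates and the phenol go back to silyl ethers and a C3a tert-butyl ester; then C2–C3 is cut (opening the only ring to an α-diazo ester), then O1–C2 (benzyl ether), then C4–C4a (aldol), then the imide N–acyl bond.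
- Forward: succinate imide and 4-methoxybenzaldehyde are joined by aldol reaction; silylation, auxiliary removal, O-benzylation and diazo transfer follow; the oxolane then closes by 1,5 C–H insertion; ester reduction, desilylation, acetylation and release of the phenol finish the route.
- Stereochemistry: C4 and C4a come from the Evans syn-aldol under the (S)-4-benzyl-oxazolidinone; C2 is set in the insertion under control of C4; C3 is set by thermodynamic equilibration of the ester to the all-trans ring.

Key step: step 10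

Assumption: the facial bias of Rh2(S-PTTL)4 (dirhodium tetrakis[N-phthaloyl-(S)-tert-leucinate]) is taken to reinforce the preference of the C4 branch for a 2,4-cis ring; if it opposed it, the enantiomeric catalyst Rh2(R-PTTL)4 would be used in step 10.

**Step 1**
Reactants: 1 4-hydroxybenzaldehyde
Product: 2 4-(triisopropylsilyloxy)benzaldehyde
Conditions: TIPSCl, imidazole, DMF, rt
Reagents that add atoms: triisopropylsilyl chloride, CC(C)[Si](Cl)(C(C)C)C(C)C
Why: Imidazole-promoted O-silylation of the phenol (silyl ether formation) leaves the aldehyde untouched and gives a phenol protecting group that should tolerate the later enolate, carbenoid and hydride steps.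

**Step 2**
Reactants: 2 4-(triisopropylsilyloxy)benzaldehyde
Product: 3 [4-(triisopropylsilyloxy)phenyl]methanol
Conditions: NaBH4, MeOH, 0 °C
Reagents that add atoms: none
Why: Borohydride reduction of an aromatic aldehyde to the benzylic alcohol, under which the aryl silyl ether should survive in cold methanol.

**Step 3**
Reactants: 3 [4-(triisopropylsilyloxy)phenyl]methanol
Product: 4 4-(triisopropylsilyloxy)benzyl 2,2,2-trichloroacetimidate
Conditions: Cl3CCN, DBU (10 mol %), CH2Cl2, 0 °C
Reagents that add atoms: trichloroacetonitrile, N#CC(Cl)(Cl)Cl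
Why: Base-catalysed addition of the alcohol to trichloroacetonitrile (trichloroacetimidate formation) gives a benzyl donor that mild acid activates, in the manner of 4-methoxybenzyl imidates.

**Step 4**
Reactants: 5 mono-tert-butyl succinate; 6 (S)-4-benzyl-2-oxazolidinone
Product: 8 tert-butyl 4-[(4S)-4-benzyl-2-oxo-1,3-oxazolidin-3-yl]-4-oxobutanoate, via mixed pivalic anhydride 7 (not isolated)
Conditions: PivCl, Et3N, THF, −20 °C; then LiCl, 6, −20 °C → rt
Reagents that add atoms: none
Why: N-acylation of the oxazolidinone through the mixed anhydride, which is attacked at the less hindered succinyl carbonyl while LiCl/Et3N activates the oxazolidinone without strong base.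

**Step 5**
Reactants: 8 tert-butyl 4-[(4S)-4-benzyl-2-oxo-1,3-oxazolidin-3-yl]-4-oxobutanoate; 9 4-methoxybenzaldehyde
Product: 12 tert-butyl (3S)-4-[(4S)-4-benzyl-2-oxo-1,3-oxazolidin-3-yl]-3-[(S)-hydroxy(4-methoxyphenyl)methyl]-4-oxobutanoate, via Z boron enolate 10 (not isolated), via boron aldolate 11 (not isolated)
Conditions: n-Bu2BOTf, i-Pr2NEt, CH2Cl2, 0 °C; 9, −78 → 0 °C; pH 7 buffer, MeOH, H2O2
Reagents that add atoms: none
Why: Evans syn-aldol reaction, in which soft enolisation gives only the Z boron enolate of the imide (the tert-butyl ester is not enolised) and the closed chair transition state, with the benzyl group shielding one enolate face, sets C4 and C4a as the syn pair of the required absolute configuration.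

**Step 6**
Reactants: 12 the syn-aldol adduct
Product: 13 tert-butyl (3S)-4-[(4S)-4-benzyl-2-oxo-1,3-oxazolidin-3-yl]-3-[(S)-(tert-butyldimethylsilyloxy)(4-methoxyphenyl)methyl]-4-oxobutanoate
Conditions: TBSOTf, 2,6-lutidine, CH2Cl2, −78 → 0 °C
Reagents that add atoms: tert-butyldimethylsilyl triflate, CC(C)(C)[Si](C)(C)OS(=O)(=O)C(F)(F)F
Why: Silyl ether formation at the hindered benzylic alcohol with the silyl triflate blocks retro-aldol cleavage and lactonisation onto the ester, and a short reaction at low temperature should spare the tert-butyl ester.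

**Step 7**
Reactants: 13 the silylated aldol imide
Product: 14 tert-butyl (3R,4S)-4-(tert-butyldimethylsilyloxy)-3-(hydroxymethyl)-4-(4-methoxyphenyl)butanoate
Conditions: LiBH4, H2O (1 equiv), Et2O, 0 °C
Reagents that add atoms: none
Why: Reductive removal of the auxiliary (imide to primary alcohol) is chemoselective for the activated exocyclic imide carbonyl over the tert-butyl ester and creates the C5 hydroxyl without touching C4 or C4a.

**Step 8**
Reactants: 14 the hydroxy ester; 4 4-(triisopropylsilyloxy)benzyl 2,2,2-trichloroacetimidate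
Product: 15 tert-butyl (3R,4S)-4-(tert-butyldimethylsilyloxy)-4-(4-methoxyphenyl)-3-{[4-(triisopropylsilyloxy)benzyloxy]methyl}butanoate
Conditions: 4 (1.5 equiv), PPTS (10 mol %), CH2Cl2, 0 °C → rt
Reagents that add atoms: none
Why: Acid-catalysed O-benzylation with a trichloroacetimidate, in which the primary alcohol captures the stabilised 4-silyloxybenzyl cation (forming O1–C2) under conditions too mild to lactonise the γ-hydroxy tert-butyl ester or ionise the benzylic silyl ether, whereas a basic Williamson alkylation would lactonise the substrate.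

**Step 9**
Reactants: 15 the benzyl ether ester
Product: 18 tert-butyl (3R,4S)-4-(tert-butyldimethylsilyloxy)-2-diazo-4-(4-methoxyphenyl)-3-{[4-(triisopropylsilyloxy)benzyloxy]methyl}butanoate, via lithium enolate 16 (not isolated), via trifluoroacetyl ester 17 (not isolated)
Conditions: LiN(i-Pr)2, THF, −78 °C; CF3CO2CH2CF3, −78 °C; NH4Cl quench, concentrate; then on the crude material p-ABSA, Et3N, H2O (1 equiv), MeCN, rt
Reagents that add atoms: 4-acetamidobenzenesulfonyl azide, CC(=O)Nc1ccc(S(=O)(=O)N=[N+]=[N-])cc1
Why: Detrifluoroacetylative (deacylative Regitz-type) diazo transfer, in which the kinetic ester enolate is C-acylated by the trifluoroacetate and the resulting 1,3-dicarbonyl takes the diazo group from the sulfonyl azide with loss of the trifluoroacetyl group as its sulfonamide, while C4 carries no acidifying group and keeps its configuration.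

**Step 10**
Reactants: 18 the α-diazo ester
Product: 20 tert-butyl (2R,3R,4R)-4-[(S)-(tert-butyldimethylsilyloxy)(4-methoxyphenyl)methyl]-2-[4-(triisopropylsilyloxy)phenyl]oxolane-3-carboxylate (all-trans), via 2,3-cis ester 19 (not isolated)
Conditions: Rh2(S-PTTL)4 (1 mol %), toluene, −78 → −40 °C; then KOt-Bu (0.3 equiv), t-BuOH/THF, 0 °C → rt
Reagents that add atoms: none
Why: The divalent rhodium dimer Rh2(S-PTTL)4 expels N2 from 18 to give an electrophilic carbenoid at C3, and hydride-like transfer of one benzylic ether hydrogen to this carbon occurs together with C2–C3 bond formation in a single asynchronous three-centre event. The closest known reaction type is the dirhodium-carboxylate-catalysed intramolecular 1,5 C–H insertion of α-alkyl-α-diazo esters into benzylic and ether C–H bonds, which gives 2-aryl-cyclopentane- and 2-aryl-oxolane-carboxylates at low temperature. The oxolane closes in the 1,5 mode: the carbenoid carbon becomes C3 and the ether CH2, four bonds away, becomes C2, through a five-membered transition-state ring. C2 is set by the existing C4 centre, whose bulky silyloxy(aryl)methyl branch is expected to sit pseudo-equatorial in the envelope-like transition state and to steer the aryl group to the same ring face (2,4-cis), with the chiral carboxylate ligands reinforcing this choice between the two diastereotopic hydrogens. C3 is expected to appear first with the ester cis to the aryl group (19) and is then set thermodynamically, since tert-butoxide enolises the ester reversibly and the ester settles trans to both neighbours. Insertion has to outrun the 1,2-hydride shift from C4–H and attack on the anisyl ring or on other C–H bonds; the bulky phthalimido-carboxylate ligands at −78 °C disfavour the hydride shift, and the targeted bond is the only C–H bond four bonds from the carbenoid carbon that is activated both by an ether oxygen and by an electron-rich aryl ring.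

**Step 11**
Reactants: 20 the all-trans oxolane ester
Product: 21 {(2R,3S,4R)-4-[(S)-(tert-butyldimethylsilyloxy)(4-methoxyphenyl)methyl]-2-[4-(triisopropylsilyloxy)phenyl]oxolan-3-yl}methanol
Conditions: LiAlH4, THF, 0 °C
Reagents that add atoms: none
Why: Hydride reduction of the ester to the primary alcohol turns C3a into CH2OH and removes the acidity of C3–H, so the configuration at C3 is fixed from here on, while both silyl ethers should survive at 0 °C.

**Step 12**
Reactants: 21 the bis-silylated alcohol
Product: 22 4-{(2R,3S,4R)-4-[(S)-hydroxy(4-methoxyphenyl)methyl]-3-(hydroxymethyl)oxolan-2-yl}phenol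
Conditions: TBAF (5 equiv), AcOH (5 equiv), THF, rt
Reagents that add atoms: none
Why: Fluoride-mediated desilylation cleaves the alkyl and the aryl silyl ether in one operation, and the acetic acid buffer keeps the liberated phenol and the two benzylic C–O bonds out of strongly basic medium.

**Step 13**
Reactants: 22 the triol
Product: 23 {(2R,3S,4R)-4-[(S)-acetoxy(4-methoxyphenyl)methyl]-2-(4-acetoxyphenyl)oxolan-3-yl}methyl acetate
Conditions: Ac2O, pyridine, DMAP (cat.), CH2Cl2, 0 °C → rt
Reagents that add atoms: acetic anhydride, CC(=O)OC(C)=O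
Why: DMAP-catalysed acetylation (esterification) of all three hydroxyl groups under basic conditions, which do not ionise the 4-methoxybenzylic position, so C4a keeps its configuration.

**Step 14**
Reactants: 23 the triacetate
Product: 24 {(2R,3S,4R)-4-[(S)-acetoxy(4-methoxyphenyl)methyl]-2-(4-hydroxyphenyl)oxolan-3-yl}methyl acetate (target)
Conditions: pyrrolidine (1.5 equiv), CH2Cl2, 0 °C
Reagents that add atoms: none
Why: Chemoselective aminolysis of the aryl acetate, because phenoxide is a far better leaving group than an alkoxide, so a small excess of a secondary amine at 0 °C should remove only the phenolic acetyl group.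

**Compound list**

1 | 4-hydroxybenzaldehyde | O=Cc1ccc(O)cc1 | starting material
2 | 4-(triisopropylsilyloxy)benzaldehyde | CC(C)[Si](Oc1ccc(C=O)cc1)(C(C)C)C(C)C | intermediate
3 | [4-(triisopropylsilyloxy)phenyl]methanol | CC(C)[Si](Oc1ccc(CO)cc1)(C(C)C)C(C)C | intermediate
4 | 4-(triisopropylsilyloxy)benzyl 2,2,2-trichloroacetimidate | CC(C)[Si](Oc1ccc(COC(=N)C(Cl)(Cl)Cl)cc1)(C(C)C)C(C)C | intermediate
5 | mono-tert-butyl succinate | CC(C)(C)OC(=O)CCC(=O)O | starting material
6 | (S)-4-benzyl-2-oxazolidinone | O=C1N[C@@H](Cc2ccccc2)CO1 | starting material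
7 | 4-tert-butoxy-4-oxobutanoic pivalic anhydride | CC(C)(C)OC(=O)CCC(=O)OC(=O)C(C)(C)C | intermediate (not isolated)
8 | tert-butyl 4-[(4S)-4-benzyl-2-oxo-1,3-oxazolidin-3-yl]-4-oxobutanoate | CC(C)(C)OC(=O)CCC(=O)N1[C@@H](Cc2ccccc2)COC1=O | intermediate
9 | 4-methoxybenzaldehyde | COc1ccc(C=O)cc1 | starting material
10 | tert-butyl (3Z)-4-[(4S)-4-benzyl-2-oxo-1,3-oxazolidin-3-yl]-4-(dibutylboranyloxy)but-3-enoate (Z boron enolate of 8) | CCCCB(CCCC)O/C(=C\CC(=O)OC(C)(C)C)N1[C@@H](Cc2ccccc2)COC1=O | intermediate (not isolated)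
11 | O-dibutylboranyl derivative of 12 (boron aldolate) | COc1ccc([C@@H](OB(CCCC)CCCC)[C@H](CC(=O)OC(C)(C)C)C(=O)N2[C@@H](Cc3ccccc3)COC2=O)cc1 | intermediate (not isolated)
12 | tert-butyl (3S)-4-[(4S)-4-benzyl-2-oxo-1,3-oxazolidin-3-yl]-3-[(S)-hydroxy(4-methoxyphenyl)methyl]-4-oxobutanoate | COc1ccc([C@@H](O)[C@H](CC(=O)OC(C)(C)C)C(=O)N2[C@@H](Cc3ccccc3)COC2=O)cc1 | intermediate
13 | tert-butyl (3S)-4-[(4S)-4-benzyl-2-oxo-1,3-oxazolidin-3-yl]-3-[(S)-(tert-butyldimethylsilyloxy)(4-methoxyphenyl)methyl]-4-oxobutanoate | COc1ccc([C@@H](O[Si](C)(C)C(C)(C)C)[C@H](CC(=O)OC(C)(C)C)C(=O)N2[C@@H](Cc3ccccc3)COC2=O)cc1 | intermediate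
14 | tert-butyl (3R,4S)-4-(tert-butyldimethylsilyloxy)-3-(hydroxymethyl)-4-(4-methoxyphenyl)butanoate | COc1ccc([C@@H](O[Si](C)(C)C(C)(C)C)[C@H](CC(=O)OC(C)(C)C)CO)cc1 | intermediate
15 | tert-butyl (3R,4S)-4-(tert-butyldimethylsilyloxy)-4-(4-methoxyphenyl)-3-{[4-(triisopropylsilyloxy)benzyloxy]methyl}butanoate | COc1ccc([C@@H](O[Si](C)(C)C(C)(C)C)[C@H](CC(=O)OC(C)(C)C)COCc2ccc(O[Si](C(C)C)(C(C)C)C(C)C)cc2)cc1 | intermediate
16 | lithium enolate of 15 (enolate geometry not defined) | COc1ccc([C@@H](O[Si](C)(C)C(C)(C)C)[C@H](C=C(O[Li])OC(C)(C)C)COCc2ccc(O[Si](C(C)C)(C(C)C)C(C)C)cc2)cc1 | intermediate (not isolated)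
17 | tert-butyl (3R,4S)-4-(tert-butyldimethylsilyloxy)-4-(4-methoxyphenyl)-2-(trifluoroacetyl)-3-{[4-(triisopropylsilyloxy)benzyloxy]methyl}butanoate (C2 epimers) | COc1ccc([C@@H](O[Si](C)(C)C(C)(C)C)[C@H](C(C(=O)C(F)(F)F)C(=O)OC(C)(C)C)COCc2ccc(O[Si](C(C)C)(C(C)C)C(C)C)cc2)cc1 | intermediate (not isolated)
18 | tert-butyl (3R,4S)-4-(tert-butyldimethylsilyloxy)-2-diazo-4-(4-methoxyphenyl)-3-{[4-(triisopropylsilyloxy)benzyloxy]methyl}butanoate | COc1ccc([C@@H](O[Si](C)(C)C(C)(C)C)[C@H](C(=[N+]=[N-])C(=O)OC(C)(C)C)COCc2ccc(O[Si](C(C)C)(C(C)C)C(C)C)cc2)cc1 | intermediate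
19 | tert-butyl (2R,3S,4R)-4-[(S)-(tert-butyldimethylsilyloxy)(4-methoxyphenyl)methyl]-2-[4-(triisopropylsilyloxy)phenyl]oxolane-3-carboxylate (ester cis to the C2 aryl group) | COc1ccc([C@@H](O[Si](C)(C)C(C)(C)C)[C@H]2CO[C@@H](c3ccc(O[Si](C(C)C)(C(C)C)C(C)C)cc3)[C@H]2C(=O)OC(C)(C)C)cc1 | intermediate (not isolated)
20 | tert-butyl (2R,3R,4R)-4-[(S)-(tert-butyldimethylsilyloxy)(4-methoxyphenyl)methyl]-2-[4-(triisopropylsilyloxy)phenyl]oxolane-3-carboxylate (all-trans) | COc1ccc([C@@H](O[Si](C)(C)C(C)(C)C)[C@H]2CO[C@@H](c3ccc(O[Si](C(C)C)(C(C)C)C(C)C)cc3)[C@@H]2C(=O)OC(C)(C)C)cc1 | intermediate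
21 | {(2R,3S,4R)-4-[(S)-(tert-butyldimethylsilyloxy)(4-methoxyphenyl)methyl]-2-[4-(triisopropylsilyloxy)phenyl]oxolan-3-yl}methanol | COc1ccc([C@@H](O[Si](C)(C)C(C)(C)C)[C@H]2CO[C@@H](c3ccc(O[Si](C(C)C)(C(C)C)C(C)C)cc3)[C@@H]2CO)cc1 | intermediate
22 | 4-{(2R,3S,4R)-4-[(S)-hydroxy(4-methoxyphenyl)methyl]-3-(hydroxymethyl)oxolan-2-yl}phenol | COc1ccc([C@@H](O)[C@H]2CO[C@@H](c3ccc(O)cc3)[C@@H]2CO)cc1 | intermediate
23 | {(2R,3S,4R)-4-[(S)-acetoxy(4-methoxyphenyl)methyl]-2-(4-acetoxyphenyl)oxolan-3-yl}methyl acetate | COc1ccc([C@@H](OC(C)=O)[C@H]2CO[C@@H](c3ccc(OC(C)=O)cc3)[C@@H]2COC(C)=O)cc1 | intermediate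
24 | {(2R,3S,4R)-4-[(S)-acetoxy(4-methoxyphenyl)methyl]-2-(4-hydroxyphenyl)oxolan-3-yl}methyl acetate (CNP0231272.1) | COc1ccc([C@@H](OC(C)=O)[C@H]2CO[C@@H](c3ccc(O)cc3)[C@@H]2COC(C)=O)cc1 | target

**Step count**

Total: 14 steps. Longest linear sequence: 11 steps (steps 4 to 14, from 5 and 6 to 24); steps 1 to 3 make the benzyl donor 4 in a side branch.

**Steps most likely to fail**

1. Step 10. The carbenoid may collapse by 1,2-hydride migration from C4–H to the α,β-unsaturated ester faster than it inserts, or the insertion may show poor facial selectivity at C2 and deliver the 2,4-trans ring. The fallback sets out from 14 and returns at 20; it makes C2–C3 by an ester aldol addition and O1–C2 by cationic cycloetherification. Alcohol 14 is silylated (TESCl, imidazole, CH2Cl2) to the triethylsilyl ether F1. LiN(i-Pr)2-mediated aldol addition of F1 to aldehyde 2 (THF, −78 °C) should give the β-hydroxy ester F2 as a mixture at the two new centres. PPTS in MeOH removes the primary triethylsilyl group and gives the diol F3. Catalytic BF3·OEt2 in CH2Cl2 at −40 °C then ionises the 4-silyloxybenzylic alcohol, and the C5 hydroxyl captures the cation to close the oxolane, with C2 settling trans to its neighbour under these reversible conditions. KOt-Bu in t-BuOH/THF finally equilibrates C3 as in step 10 and should give 20 alongside a diastereomer.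

2. Step 9. C-acylation of the hindered, β-branched enolate may be incomplete or divert to O-acylation, so that the diazo transfer has no activated substrate and returns ester 15. The fallback sets out from 15 and returns at 18; it replaces acylation by amination. Treatment of 15 with KN(SiMe3)2 in THF at −78 °C, then 2,4,6-triisopropylbenzenesulfonyl azide and an acetic acid quench (electrophilic azidation), should give the α-azido ester F4. The phosphine-mediated conversion of an α-azido ester into a diazo ester (N-succinimidyl 3-(diphenylphosphino)propanoate, THF/H2O, then NaHCO3) then leads to 18 under nearly neutral conditions.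

3. Step 8. The acid that activates the imidate may instead lactonise the γ-hydroxy tert-butyl ester, or the imidate may rearrange to the N-benzyl trichloroacetamide before the alcohol captures it. The fallback sets out from 14 and returns at 15; it replaces alkylation by reductive etherification. Alcohol 14 is converted (TMSCl, Et3N, CH2Cl2) into the trimethylsilyl ether F5, which with aldehyde 2, Et3SiH and catalytic TMSOTf in CH2Cl2 at −78 °C should give ether 15 directly through the aryl-stabilised oxocarbenium ion.

**Further compounds**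

F1 | step 10 | tert-butyl (3R,4S)-4-(tert-butyldimethylsilyloxy)-4-(4-methoxyphenyl)-3-[(triethylsilyloxy)methyl]butanoate | COc1ccc([C@@H](O[Si](C)(C)C(C)(C)C)[C@H](CC(=O)OC(C)(C)C)CO[Si](CC)(CC)CC)cc1
F2 | step 10 | tert-butyl (3R,4S)-4-(tert-butyldimethylsilyloxy)-2-{hydroxy[4-(triisopropylsilyloxy)phenyl]methyl}-4-(4-methoxyphenyl)-3-[(triethylsilyloxy)methyl]butanoate (mixture at the two new centres) | COc1ccc([C@@H](O[Si](C)(C)C(C)(C)C)[C@H](C(C(O)c2ccc(O[Si](C(C)C)(C(C)C)C(C)C)cc2)C(=O)OC(C)(C)C)CO[Si](CC)(CC)CC)cc1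
F3 | step 10 | tert-butyl (3R,4S)-4-(tert-butyldimethylsilyloxy)-2-{hydroxy[4-(triisopropylsilyloxy)phenyl]methyl}-3-(hydroxymethyl)-4-(4-methoxyphenyl)butanoate (mixture at the two new centres) | COc1ccc([C@@H](O[Si](C)(C)C(C)(C)C)[C@H](C(C(O)c2ccc(O[Si](C(C)C)(C(C)C)C(C)C)cc2)C(=O)OC(C)(C)C)CO)cc1
F4 | step 9 | tert-butyl (3R,4S)-2-azido-4-(tert-butyldimethylsilyloxy)-4-(4-methoxyphenyl)-3-{[4-(triisopropylsilyloxy)benzyloxy]methyl}butanoate (C2 epimers) | COc1ccc([C@@H](O[Si](C)(C)C(C)(C)C)[C@H](C(N=[N+]=[N-])C(=O)OC(C)(C)C)COCc2ccc(O[Si](C(C)C)(C(C)C)C(C)C)cc2)cc1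
F5 | step 8 | tert-butyl (3R,4S)-4-(tert-butyldimethylsilyloxy)-4-(4-methoxyphenyl)-3-[(trimethylsilyloxy)methyl]butanoate | COc1ccc([C@@H](O[Si](C)(C)C(C)(C)C)[C@H](CC(=O)OC(C)(C)C)CO[Si](C)(C)C)cc1
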